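**Plan**

Locants follow the name 12-oxabicyclo[9.1.0]dodecane: C1 (oxirane carbon with CH3), C2 (carbinol), C3=C4, C5 (quaternary), C6, C7=C8 (C8 carries CH2OH), C9, C10, C11 (oxirane CH), O12.
Cuts: the ester C–O at C2; the ring bond C2–C3; the chain bonds C8–C9 and C7=C8; the C4–C5 bond at the quaternary carbon.
Enabling feature: in the eleven-membered carbocycle, C2 is an allylic carbinol carbon between the (E)-C3=C4 alkene and the oxirane carbon C1, the retron of an alkenyl-metal addition to an α,β-epoxy aldehyde; C1 is quaternary, so this aldehyde cannot enolise, and its C1–O12 bond directs the carbonyl face.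
Forward: geraniol gives the C3–C8 arm with the quaternary carbon and propargyl alcohol gives the C9–C2 arm; a B-alkyl Suzuki coupling joins them at C8–C9; the oxirane is made on the open chain; the eleven-membered ring is closed last at C2–C3, followed by acylation and desilylation.
Stereochemistry: C5 from a catalyst-controlled enantioselective SN2' alkynylation; C1 and C11 from a Sharpless epoxidation of a (Z)-allylic alcohol; C2 from the oxirane (Cornforth control) during ring closure; alkene geometries from a stabilised-ylide Wittig reaction (C7=C8), an anti-carbomagnesiation (Z-alkene, later the cis-oxirane) and a syn-hydrostannation (C3=C4).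

Key step: step 15

Remark: ethyl bromo(triphenylphosphoranylidene)acetate (9) is treated as a purchasable reagent (otherwise one step from Ph3P=CHCO2Et and NBS).
Remark: in step 2 the enantiomer of the chiral NHC ligand is the one that delivers the (S) centre.
Remark: the CIP descriptor of the methyl-bearing oxirane carbon changes with its neighbour (2S in 24, 2R in 25, 1S in 27, 1R in 29 and 30) without any change of configuration.

**Route**

Step 1
Reactants: 1 geraniol
Product: 2 diethyl (2E)-3,7-dimethylocta-2,6-dien-1-yl phosphate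
Conditions: ClP(O)(OEt)2, Et3N, DMAP (cat.), CH2Cl2, 0 °C → rt
Reagents that add atoms: diethyl chlorophosphate, CCOP(=O)(Cl)OCC
Why: O-phosphorylation of a primary allylic alcohol should proceed without touching the (E)-alkene; no stereocentre is formed.

Step 2
Reactants: 2 diethyl (2E)-3,7-dimethylocta-2,6-dien-1-yl phosphate; 3 ethynyltrimethylsilane
Product: 5 [(3S)-3-ethenyl-3,7-dimethyloct-6-en-1-yn-1-yl]trimethylsilane, via alkynylalane 4 (not isolated)
Conditions: 3, DIBAL-H, Et3N (5 mol%), hexanes, 50 °C; then 2, CuCl2·2H2O (5 mol%), chiral sulfonate-bridged NHC–Ag complex (2.5 mol%), THF, −15 °C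
Reagents that add atoms: none
Why: NHC–Cu-catalysed enantioselective allylic substitution (SN2') should deliver the alkynyl group to the γ-carbon of the trisubstituted allylic phosphate, creating the vinyl group and the all-carbon quaternary centre, whose (S) configuration is set by the chiral ligand discriminating the two alkene faces.

Step 3
Reactants: 5 [(3S)-3-ethenyl-3,7-dimethyloct-6-en-1-yn-1-yl]trimethylsilane
Product: 7 (3S)-3,7-dimethyl-3-[(trimethylsilyl)ethynyl]oct-6-en-1-ol, via alkylborane 6 (not isolated)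
Conditions: 9-BBN-H (1.2 equiv), THF, 0 °C → rt; then H2O2, aq. NaOAc, 0 °C → rt
Reagents that add atoms: hydrogen peroxide, OO
Why: Hydroboration–oxidation with 9-BBN should attack only the monosubstituted alkene (boron at the terminal carbon) and leave the trisubstituted alkene and the silylalkyne alone; no stereocentre is formed.

Step 4
Reactants: 7 (3S)-3,7-dimethyl-3-[(trimethylsilyl)ethynyl]oct-6-en-1-ol
Product: 8 (3S)-3,7-dimethyl-3-[(trimethylsilyl)ethynyl]oct-6-enal
Conditions: Dess–Martin periodinane, NaHCO3, CH2Cl2, 0 °C → rt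
Reagents that add atoms: none
Why: Dess–Martin oxidation of a primary alcohol to the aldehyde is mild and buffered, and the quaternary centre cannot epimerise.

Step 5
Reactants: 8 (3S)-3,7-dimethyl-3-[(trimethylsilyl)ethynyl]oct-6-enal; 9 ethyl bromo(triphenylphosphoranylidene)acetate
Product: 10 ethyl (2Z,5S)-2-bromo-5,9-dimethyl-5-[(trimethylsilyl)ethynyl]deca-2,8-dienoate
Conditions: toluene, 60 °C
Reagents that add atoms: none
Why: Wittig olefination with a stabilised α-bromo ylide should place the ester trans to the alkyl chain, i.e. give the (Z)-α-bromo enoate that fixes the later C7=C8 geometry.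

Step 6
Reactants: 10 ethyl (2Z,5S)-2-bromo-5,9-dimethyl-5-[(trimethylsilyl)ethynyl]deca-2,8-dienoate
Product: 11 (2Z,5S)-2-bromo-5,9-dimethyl-5-[(trimethylsilyl)ethynyl]deca-2,8-dien-1-ol
Conditions: DIBAL-H (2.3 equiv), CH2Cl2, −78 °C; Rochelle salt work-up
Reagents that add atoms: none
Why: 1,2-Reduction of the enoate by DIBAL-H at low temperature should spare the alkenyl bromide and the silylalkyne and keep the alkene geometry.

Step 7
Reactants: 11 (2Z,5S)-2-bromo-5,9-dimethyl-5-[(trimethylsilyl)ethynyl]deca-2,8-dien-1-ol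
Product: 12 {[(2Z,5S)-2-bromo-5,9-dimethyl-5-[(trimethylsilyl)ethynyl]deca-2,8-dien-1-yl]oxy}(tert-butyl)dimethylsilane
Conditions: TBSCl, imidazole, DMF, rt
Reagents that add atoms: tert-butyldimethylsilyl chloride, CC(C)(C)[Si](C)(C)Cl
Why: Silylation of the primary allylic alcohol masks the future C8 hydroxymethyl group so that only the other allylic alcohol is epoxidised and oxidised later.

Step 8
Reactants: 13 prop-2-yn-1-ol; 14 methylmagnesium bromide
Product: 16 (2Z)-3-iodo-2-methylprop-2-en-1-ol, via alkenylmagnesium chelate 15 (not isolated)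
Conditions: 14 (2.5 equiv), CuI (10 mol%), THF, −10 °C → rt; then I2, −10 °C
Reagents that add atoms: iodine, II
Why: Copper-catalysed anti-carbomagnesiation of the propargylic alkoxide should put methyl on C2 and magnesium on C3 inside a five-membered chelate, and iodinolysis with retention then gives the (Z)-iodide.

Step 9
Reactants: 16 (2Z)-3-iodo-2-methylprop-2-en-1-ol; 17 tributyl(ethenyl)stannane
Product: 18 (2Z)-2-methylpenta-2,4-dien-1-ol
Conditions: Pd(PPh3)4 (3 mol%), CuI (10 mol%), DMF, rt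
Reagents that add atoms: none
Why: Stille coupling of an alkenyl iodide proceeds with retention of the (Z) geometry and tolerates the free hydroxyl.

Step 10
Reactants: 18 (2Z)-2-methylpenta-2,4-dien-1-ol; 12 {[(2Z,5S)-2-bromo-5,9-dimethyl-5-[(trimethylsilyl)ethynyl]deca-2,8-dien-1-yl]oxy}(tert-butyl)dimethylsilane
Product: 20 (2Z,6E,9S)-6-{[(tert-butyldimethylsilyl)oxy]methyl}-2,9,13-trimethyl-9-[(trimethylsilyl)ethynyl]tetradeca-2,6,12-trien-1-ol, via homoallylic borane 19 (not isolated)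
Conditions: 18, 9-BBN-H (2.2 equiv), THF, 0 °C → rt; then 12, PdCl2(dppf) (5 mol%), AsPh3, Cs2CO3, DMF/H2O, rt
Reagents that add atoms: none
Why: B-alkyl Suzuki–Miyaura coupling: 9-BBN should add to the terminal CH2 of the diene (the hydroxyl is carried as its borinate and released on work-up), and the sp3–sp2 coupling replaces bromine with retention, so the C7=C8 geometry from step 5 is kept.

Step 11
Reactants: 20 (2Z,6E,9S)-6-{[(tert-butyldimethylsilyl)oxy]methyl}-2,9,13-trimethyl-9-[(trimethylsilyl)ethynyl]tetradeca-2,6,12-trien-1-ol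
Product: 21 (2Z,6E,9S)-6-{[(tert-butyldimethylsilyl)oxy]methyl}-9-ethynyl-2,9,13-trimethyltetradeca-2,6,12-trien-1-ol
Conditions: K2CO3 (0.2 equiv), MeOH, rt
Reagents that add atoms: none
Why: Methoxide-mediated protiodesilylation cleaves only the alkynyl C–Si bond; the TBS ether is stable under these conditions.

Step 12
Reactants: 21 (2Z,6E,9S)-6-{[(tert-butyldimethylsilyl)oxy]methyl}-9-ethynyl-2,9,13-trimethyltetradeca-2,6,12-trien-1-ol
Product: 23 (2Z,6E,9S)-6-{[(tert-butyldimethylsilyl)oxy]methyl}-9-[(E)-2-iodoethenyl]-2,9,13-trimethyltetradeca-2,6,12-trien-1-ol, via vinylstannane 22 (not isolated)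
Conditions: Bu3SnH (1.2 equiv), PdCl2(PPh3)2 (2 mol%), THF, 0 °C; then I2, CH2Cl2, 0 °C
Reagents that add atoms: iodine, II
Why: Pd-catalysed syn-hydrostannation should place tin on the terminal carbon of the alkyne next to the quaternary centre, and iododestannylation with retention then gives the (E)-alkenyl iodide.

Step 13
Reactants: 23 (2Z,6E,9S)-6-{[(tert-butyldimethylsilyl)oxy]methyl}-9-[(E)-2-iodoethenyl]-2,9,13-trimethyltetradeca-2,6,12-trien-1-ol
Product: 24 [(2S,3R)-3-[(3E,6S)-3-{[(tert-butyldimethylsilyl)oxy]methyl}-6-[(E)-2-iodoethenyl]-6,10-dimethylundeca-3,9-dien-1-yl]-2-methyloxiran-2-yl]methanol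
Conditions: Ti(OiPr)4 (20 mol%), L-(+)-diethyl tartrate (25 mol%), TBHP, 4 Å MS, CH2Cl2, −20 °C
Reagents that add atoms: tert-butyl hydroperoxide, CC(C)(C)OO
Why: Sharpless asymmetric epoxidation should epoxidise only the alkene of the free allylic alcohol; the Ti/L-(+)-tartrate complex selects the face that gives the (2S,3R) epoxy alcohol (same sense as nerol), and the (Z)-alkene becomes the cis-oxirane.

Step 14
Reactants: 24 [(2S,3R)-3-[(3E,6S)-3-{[(tert-butyldimethylsilyl)oxy]methyl}-6-[(E)-2-iodoethenyl]-6,10-dimethylundeca-3,9-dien-1-yl]-2-methyloxiran-2-yl]methanol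
Product: 25 (2R,3R)-3-[(3E,6S)-3-{[(tert-butyldimethylsilyl)oxy]methyl}-6-[(E)-2-iodoethenyl]-6,10-dimethylundeca-3,9-dien-1-yl]-2-methyloxirane-2-carbaldehyde
Conditions: Dess–Martin periodinane, NaHCO3, CH2Cl2, 0 °C
Reagents that add atoms: none
Why: Buffered Dess–Martin oxidation gives the α,β-epoxy aldehyde, which has no α-hydrogen and therefore cannot epimerise.

Step 15
Reactants: 25 (2R,3R)-3-[(3E,6S)-3-{[(tert-butyldimethylsilyl)oxy]methyl}-6-[(E)-2-iodoethenyl]-6,10-dimethylundeca-3,9-dien-1-yl]-2-methyloxirane-2-carbaldehyde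
Product: 27 (1S,2S,3E,5S,7E,11R)-8-{[(tert-butyldimethylsilyl)oxy]methyl}-1,5-dimethyl-5-(4-methylpent-3-en-1-yl)-12-oxabicyclo[9.1.0]dodeca-3,7-dien-2-ol, via alkenylchromium species 26 (not isolated)
Conditions: CrCl2 (10 equiv), NiCl2 (2 mol% of Cr), degassed DMSO, rt, syringe-pump addition of 25 (final 0.003 M); aqueous work-up
Reagents that add atoms: none
Why: Ni(0), formed from NiCl2 by CrCl2, inserts into the alkenyl C–I bond with retention and transmetalates to chromium(III), and the (E)-alkenylchromium 26 adds to the tethered aldehyde (intramolecular Nozaki–Hiyama–Kishi reaction); the closest known reaction types are NHK closures of medium and large carbocycles and NHK additions to α-oxygenated aldehydes. The eleven-membered carbocycle is closed by an 11-exo-trig 1,2-addition that forms C2–C3; the oxirane is already in place and no other ring forms. The new stereocentre C2 is controlled by the oxirane carbon C1: with C2=O antiperiplanar to the C1–O12 bond (Cornforth arrangement) the alkenyl carbon should approach anti to C11, whose cis substituent C10 (the start of the tether) shields the other face, giving the 2S alcohol anti to the oxirane oxygen. C1 is quaternary, so the aldehyde can neither enolise nor epimerise, and the (E) geometry of C3=C4 is carried over from the iodide. The step needs chemoselectivity for the aldehyde over the oxirane and the silyl ether, which the non-basic alkenylchromium provides, and ring closure over intermolecular coupling, which slow addition at high dilution secures.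

Step 16
Reactants: 27 (1S,2S,3E,5S,7E,11R)-8-{[(tert-butyldimethylsilyl)oxy]methyl}-1,5-dimethyl-5-(4-methylpent-3-en-1-yl)-12-oxabicyclo[9.1.0]dodeca-3,7-dien-2-ol; 28 3-methylbut-2-enoyl chloride
Product: 29 (1R,2S,3E,5S,7E,11R)-8-{[(tert-butyldimethylsilyl)oxy]methyl}-1,5-dimethyl-5-(4-methylpent-3-en-1-yl)-12-oxabicyclo[9.1.0]dodeca-3,7-dien-2-yl 3-methylbut-2-enoate
Conditions: pyridine, DMAP (0.2 equiv), CH2Cl2, 0 °C → rt
Reagents that add atoms: none
Why: DMAP-catalysed O-acylation of the secondary allylic alcohol does not touch the C2–O bond, so the configuration is retained; pyridine rather than a trialkylamine avoids deconjugation of the acyl group.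

Step 17
Reactants: 29 (1R,2S,3E,5S,7E,11R)-8-{[(tert-butyldimethylsilyl)oxy]methyl}-1,5-dimethyl-5-(4-methylpent-3-en-1-yl)-12-oxabicyclo[9.1.0]dodeca-3,7-dien-2-yl 3-methylbut-2-enoate
Product: 30 (1R,2S,3E,5S,7E,11R)-8-(hydroxymethyl)-1,5-dimethyl-5-(4-methylpent-3-en-1-yl)-12-oxabicyclo[9.1.0]dodeca-3,7-dien-2-yl 3-methylbut-2-enoate
Conditions: HF·pyridine, pyridine, THF, 0 °C → rt
Reagents that add atoms: none
Why: Buffered fluoride desilylation should free the primary allylic alcohol without opening the trisubstituted oxirane or cleaving the ester.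

**Compound list**

1 | geraniol, (2E)-3,7-dimethylocta-2,6-dien-1-ol | CC(C)=CCC/C(C)=C/CO | starting material
2 | diethyl (2E)-3,7-dimethylocta-2,6-dien-1-yl phosphate | CC(C)=CCC/C(C)=C/COP(=O)(OCC)OCC | intermediate
3 | ethynyltrimethylsilane | C#C[Si](C)(C)C | starting material
4 | diisobutyl[(trimethylsilyl)ethynyl]alumane (formed in situ) | CC(C)C[Al](CC(C)C)C#C[Si](C)(C)C | intermediate
5 | [(3S)-3-ethenyl-3,7-dimethyloct-6-en-1-yn-1-yl]trimethylsilane | CC(C)=CCC[C@@](C)(C=C)C#C[Si](C)(C)C | intermediate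
6 | 9-{(3R)-3,7-dimethyl-3-[(trimethylsilyl)ethynyl]oct-6-en-1-yl}-9-borabicyclo[3.3.1]nonane (formed in situ) | CC(C)=CCC[C@@](C)(CCB1C2CCCC1CCC2)C#C[Si](C)(C)C | intermediate
7 | (3S)-3,7-dimethyl-3-[(trimethylsilyl)ethynyl]oct-6-en-1-ol | CC(C)=CCC[C@@](C)(CCO)C#C[Si](C)(C)C | intermediate
8 | (3S)-3,7-dimethyl-3-[(trimethylsilyl)ethynyl]oct-6-enal | CC(C)=CCC[C@@](C)(CC=O)C#C[Si](C)(C)C | intermediate
9 | ethyl bromo(triphenylphosphoranylidene)acetate | CCOC(=O)C(Br)=P(c1ccccc1)(c1ccccc1)c1ccccc1 | starting material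
10 | ethyl (2Z,5S)-2-bromo-5,9-dimethyl-5-[(trimethylsilyl)ethynyl]deca-2,8-dienoate | CCOC(=O)/C(Br)=C/C[C@](C)(CCC=C(C)C)C#C[Si](C)(C)C | intermediate
11 | (2Z,5S)-2-bromo-5,9-dimethyl-5-[(trimethylsilyl)ethynyl]deca-2,8-dien-1-ol | OC/C(Br)=C/C[C@](C)(CCC=C(C)C)C#C[Si](C)(C)C | intermediate
12 | {[(2Z,5S)-2-bromo-5,9-dimethyl-5-[(trimethylsilyl)ethynyl]deca-2,8-dien-1-yl]oxy}(tert-butyl)dimethylsilane | CC(C)(C)[Si](C)(C)OC/C(Br)=C/C[C@](C)(CCC=C(C)C)C#C[Si](C)(C)C | intermediate
13 | prop-2-yn-1-ol | C#CCO | starting material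
14 | methylmagnesium bromide | C[Mg]Br | starting material
15 | bromomagnesium (2Z)-3-(bromomagnesio)-2-methylprop-2-en-1-olate (formed in situ) | Br[Mg]OC/C(C)=C\[Mg]Br | intermediate
16 | (2Z)-3-iodo-2-methylprop-2-en-1-ol | OC/C(C)=C\I | intermediate
17 | tributyl(ethenyl)stannane | C=C[Sn](CCCC)(CCCC)CCCC | starting material
18 | (2Z)-2-methylpenta-2,4-dien-1-ol | OC/C(C)=C\C=C | intermediate
19 | 9-{[(2Z)-5-(9-borabicyclo[3.3.1]nonan-9-yl)-2-methylpent-2-en-1-yl]oxy}-9-borabicyclo[3.3.1]nonane (formed in situ) | B1(OC/C(C)=C\CCB2C3CCCC2CCC3)C2CCCC1CCC2 | intermediate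
20 | (2Z,6E,9S)-6-{[(tert-butyldimethylsilyl)oxy]methyl}-2,9,13-trimethyl-9-[(trimethylsilyl)ethynyl]tetradeca-2,6,12-trien-1-ol | OC/C(C)=C\CC/C(CO[Si](C)(C)C(C)(C)C)=C\C[C@](C)(CCC=C(C)C)C#C[Si](C)(C)C | intermediate
21 | (2Z,6E,9S)-6-{[(tert-butyldimethylsilyl)oxy]methyl}-9-ethynyl-2,9,13-trimethyltetradeca-2,6,12-trien-1-ol | OC/C(C)=C\CC/C(CO[Si](C)(C)C(C)(C)C)=C\C[C@](C)(CCC=C(C)C)C#C | intermediate
22 | (2Z,6E,9S)-6-{[(tert-butyldimethylsilyl)oxy]methyl}-2,9,13-trimethyl-9-[(E)-2-(tributylstannyl)ethenyl]tetradeca-2,6,12-trien-1-ol (formed in situ) | OC/C(C)=C\CC/C(CO[Si](C)(C)C(C)(C)C)=C\C[C@](C)(CCC=C(C)C)/C=C/[Sn](CCCC)(CCCC)CCCC | intermediate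
23 | (2Z,6E,9S)-6-{[(tert-butyldimethylsilyl)oxy]methyl}-9-[(E)-2-iodoethenyl]-2,9,13-trimethyltetradeca-2,6,12-trien-1-ol | OC/C(C)=C\CC/C(CO[Si](C)(C)C(C)(C)C)=C\C[C@](C)(CCC=C(C)C)/C=C/I | intermediate
24 | [(2S,3R)-3-[(3E,6S)-3-{[(tert-butyldimethylsilyl)oxy]methyl}-6-[(E)-2-iodoethenyl]-6,10-dimethylundeca-3,9-dien-1-yl]-2-methyloxiran-2-yl]methanol | OC[C@]1(C)O[C@@H]1CC/C(CO[Si](C)(C)C(C)(C)C)=C\C[C@](C)(CCC=C(C)C)/C=C/I | intermediate
25 | (2R,3R)-3-[(3E,6S)-3-{[(tert-butyldimethylsilyl)oxy]methyl}-6-[(E)-2-iodoethenyl]-6,10-dimethylundeca-3,9-dien-1-yl]-2-methyloxirane-2-carbaldehyde | O=C[C@]1(C)O[C@@H]1CC/C(CO[Si](C)(C)C(C)(C)C)=C\C[C@](C)(CCC=C(C)C)/C=C/I | intermediate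
26 | (E)-alkenylchromium(III) dichloride derived from 25, C–I replaced by C–CrCl2 (formed in situ) | O=C[C@]1(C)O[C@@H]1CC/C(CO[Si](C)(C)C(C)(C)C)=C\C[C@](C)(CCC=C(C)C)/C=C/[Cr](Cl)Cl | intermediate
27 | (1S,2S,3E,5S,7E,11R)-8-{[(tert-butyldimethylsilyl)oxy]methyl}-1,5-dimethyl-5-(4-methylpent-3-en-1-yl)-12-oxabicyclo[9.1.0]dodeca-3,7-dien-2-ol | CC(C)=CCC[C@]1(C)/C=C/[C@H](O)[C@]2(C)O[C@@H]2CC/C(CO[Si](C)(C)C(C)(C)C)=C\C1 | intermediate
28 | 3-methylbut-2-enoyl chloride | CC(C)=CC(=O)Cl | starting material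
29 | (1R,2S,3E,5S,7E,11R)-8-{[(tert-butyldimethylsilyl)oxy]methyl}-1,5-dimethyl-5-(4-methylpent-3-en-1-yl)-12-oxabicyclo[9.1.0]dodeca-3,7-dien-2-yl 3-methylbut-2-enoate | CC(C)=CCC[C@]1(C)/C=C/[C@H](OC(=O)C=C(C)C)[C@]2(C)O[C@@H]2CC/C(CO[Si](C)(C)C(C)(C)C)=C\C1 | intermediate
30 | (1R,2S,3E,5S,7E,11R)-8-(hydroxymethyl)-1,5-dimethyl-5-(4-methylpent-3-en-1-yl)-12-oxabicyclo[9.1.0]dodeca-3,7-dien-2-yl 3-methylbut-2-enoate | CC(C)=CCC[C@]1(C)/C=C/[C@H](OC(=O)C=C(C)C)[C@]2(C)O[C@@H]2CC/C(CO)=C\C1 | target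

**Summary**

Total step count: 17. Longest linear sequence: 15 steps (steps 1–7 and 10–17, from geraniol); the dienol branch (steps 8–9) has 2 steps.

Steps most likely to fail:

1. Step 15. The tethered alkenylchromium may attack the other carbonyl face, because strain in the eleven-membered transition state can override the Cornforth preference and erode the selectivity at C2. The fallback sets out from 25 and comes back at 27. The ring is closed as in step 15 without regard to selectivity, giving 27 together with its C2 epimer (1S,2R,3E,5S,7E,11R)-8-{[(tert-butyldimethylsilyl)oxy]methyl}-1,5-dimethyl-5-(4-methylpent-3-en-1-yl)-12-oxabicyclo[9.1.0]dodeca-3,7-dien-2-ol F1. The mixture is oxidised with Dess–Martin periodinane to the single epoxy enone (1R,3E,5S,7E,11R)-8-{[(tert-butyldimethylsilyl)oxy]methyl}-1,5-dimethyl-5-(4-methylpent-3-en-1-yl)-12-oxabicyclo[9.1.0]dodeca-3,7-dien-2-one F2. Reduction of F2 with Zn(BH4)2 in Et2O at −30 °C should return 27, since zinc-bridged 1,2-hydride delivery to α,β-epoxy ketones is known to give the erythro (anti) epoxy alcohol; C2 is then set by ketone reduction instead of C–C bond formation.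

2. Step 2. Enantiofacial discrimination between the methyl and the homoprenyl substituent of the dialkyl-substituted alkene may be insufficient, or direct SN2 substitution may compete. The fallback sets out from 1 and comes back at 5. Sharpless epoxidation of geraniol with D-(−)-diethyl tartrate should give [(2R,3R)-3-methyl-3-(4-methylpent-3-en-1-yl)oxiran-2-yl]methanol F3. Diethylaluminium (trimethylsilyl)acetylide (from 3, n-BuLi and Et2AlCl, toluene, 0 °C) should open the epoxy alcohol at the tertiary carbon with inversion to (2S,3R)-3,7-dimethyl-3-[(trimethylsilyl)ethynyl]oct-6-ene-1,2-diol F4. Garegg–Samuelsson deoxygenation (I2, PPh3, imidazole, toluene, reflux) then converts the 1,2-diol into the vinyl group of 5. The quaternary centre is thus set by stereospecific substitution of a Sharpless-derived epoxide instead of by a catalytic SN2' reaction.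

3. Step 10. The homoallylic borane may undergo protodeboronation or β-hydride elimination at the hindered 2-bromoalkene, and the alkynyl silyl group may be lost under the aqueous base with subsequent palladium-mediated alkyne coupling. The fallback sets out from 18 (and uses aldehyde 8) and comes back at 20; it replaces the cross-coupling by a Wittig union that forms C7=C8 directly.
   - Dienol 18 is protected (NaH, PMBCl) as 1-methoxy-4-({[(2Z)-2-methylpenta-2,4-dien-1-yl]oxy}methyl)benzene F5.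
   - Hydroboration–oxidation (9-BBN; H2O2, NaOH) gives (3Z)-5-[(4-methoxybenzyl)oxy]-4-methylpent-3-en-1-ol F6.
   - I2, PPh3 and imidazole give 1-({[(2Z)-5-iodo-2-methylpent-2-en-1-yl]oxy}methyl)-4-methoxybenzene F7.
   - Alkylation of Ph3P=CHCO2Et (2 equiv, MeCN, reflux, transylidation) gives ethyl (5Z)-7-[(4-methoxybenzyl)oxy]-6-methyl-2-(triphenylphosphoranylidene)hept-5-enoate F8.
   - Wittig reaction of F8 with 8 (toluene, 90 °C) should give, with the ester trans to C6, ethyl (2E,5S)-2-{(3Z)-5-[(4-methoxybenzyl)oxy]-4-methylpent-3-en-1-yl}-5,9-dimethyl-5-[(trimethylsilyl)ethynyl]deca-2,8-dienoate F9.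
   - DIBAL-H gives (2E,5S)-2-{(3Z)-5-[(4-methoxybenzyl)oxy]-4-methylpent-3-en-1-yl}-5,9-dimethyl-5-[(trimethylsilyl)ethynyl]deca-2,8-dien-1-ol F10.
   - TBSCl and imidazole give tert-butyl{[(2E,5S)-2-{(3Z)-5-[(4-methoxybenzyl)oxy]-4-methylpent-3-en-1-yl}-5,9-dimethyl-5-[(trimethylsilyl)ethynyl]deca-2,8-dien-1-yl]oxy}dimethylsilane F11.
   - DDQ (CH2Cl2, pH 7 buffer) removes the PMB group and returns 20.

**Further compounds**

F1 | step 15 | (1S,2R,3E,5S,7E,11R)-8-{[(tert-butyldimethylsilyl)oxy]methyl}-1,5-dimethyl-5-(4-methylpent-3-en-1-yl)-12-oxabicyclo[9.1.0]dodeca-3,7-dien-2-ol | CC(C)=CCC[C@]1(C)/C=C/[C@@H](O)[C@]2(C)O[C@@H]2CC/C(CO[Si](C)(C)C(C)(C)C)=C\C1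
F2 | step 15 | (1R,3E,5S,7E,11R)-8-{[(tert-butyldimethylsilyl)oxy]methyl}-1,5-dimethyl-5-(4-methylpent-3-en-1-yl)-12-oxabicyclo[9.1.0]dodeca-3,7-dien-2-one | CC(C)=CCC[C@]1(C)/C=C/C(=O)[C@]2(C)O[C@@H]2CC/C(CO[Si](C)(C)C(C)(C)C)=C\C1
F3 | step 2 | [(2R,3R)-3-methyl-3-(4-methylpent-3-en-1-yl)oxiran-2-yl]methanol | OC[C@H]1O[C@]1(C)CCC=C(C)C
F4 | step 2 | (2S,3R)-3,7-dimethyl-3-[(trimethylsilyl)ethynyl]oct-6-ene-1,2-diol | OC[C@@H](O)[C@](C)(CCC=C(C)C)C#C[Si](C)(C)C
F5 | step 10 | 1-methoxy-4-({[(2Z)-2-methylpenta-2,4-dien-1-yl]oxy}methyl)benzene | COc1ccc(COC/C(C)=C\C=C)cc1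
F6 | step 10 | (3Z)-5-[(4-methoxybenzyl)oxy]-4-methylpent-3-en-1-ol | COc1ccc(COC/C(C)=C\CCO)cc1
F7 | step 10 | 1-({[(2Z)-5-iodo-2-methylpent-2-en-1-yl]oxy}methyl)-4-methoxybenzene | COc1ccc(COC/C(C)=C\CCI)cc1
F8 | step 10 | ethyl (5Z)-7-[(4-methoxybenzyl)oxy]-6-methyl-2-(triphenylphosphoranylidene)hept-5-enoate | CCOC(=O)C(CC/C=C(/C)COCc1ccc(OC)cc1)=P(c1ccccc1)(c1ccccc1)c1ccccc1
F9 | step 10 | ethyl (2E,5S)-2-{(3Z)-5-[(4-methoxybenzyl)oxy]-4-methylpent-3-en-1-yl}-5,9-dimethyl-5-[(trimethylsilyl)ethynyl]deca-2,8-dienoate | CCOC(=O)/C(CC/C=C(/C)COCc1ccc(OC)cc1)=C/C[C@](C)(CCC=C(C)C)C#C[Si](C)(C)C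
F10 | step 10 | (2E,5S)-2-{(3Z)-5-[(4-methoxybenzyl)oxy]-4-methylpent-3-en-1-yl}-5,9-dimethyl-5-[(trimethylsilyl)ethynyl]deca-2,8-dien-1-ol | OC/C(CC/C=C(/C)COCc1ccc(OC)cc1)=C/C[C@](C)(CCC=C(C)C)C#C[Si](C)(C)C
F11 | step 10 | tert-butyl{[(2E,5S)-2-{(3Z)-5-[(4-methoxybenzyl)oxy]-4-methylpent-3-en-1-yl}-5,9-dimethyl-5-[(trimethylsilyl)ethynyl]deca-2,8-dien-1-yl]oxy}dimethylsilane | CC(C)(C)[Si](C)(C)OC/C(CC/C=C(/C)COCc1ccc(OC)cc1)=C/C[C@](C)(CCC=C(C)C)C#C[Si](C)(C)C
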